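**Retrosynthetic overview**
1. The strategy rests on the 1,6-dioxaspiro[4.4]nonane. Ring A is O1', C2' (tether), C3', C4', spiro C5'; ring B is C5', O6', C7' (methyl), C8', C9'. The oxygens on C2' and C5' stand in a dissonant 1,4 relationship. O1'–C5' is therefore bought as an ester bond, and C4'–C5' is made by olefinating that ester carbon with alkene carbon C4'.
2. The phthalide comes last. The C3–aryl bond and the lactone C–O bond lead back to a spiroketal heptanal and methyl 2-iodo-4,6-dimethoxybenzoate; a catalytic asymmetric arylzinc addition–lactonization sets C3.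
3. Ring B: O6'–C5' leads back to a hydroxy-tethered 2,3-dihydrofuran; a catalyst-controlled kinetic spiroacetalization sets C5'.
4. Ring A: C4'=C5' leads back to a homoallylic ester (titanium alkylidene). The ester is the C2' carbinol (iridium allylation of monobenzyl octanediol) acylated with the C7' acid from (S)-γ-valerolactone.
5. Order of ring formation: A (step 6), B (step 8), lactone (step 14). The arene is bought.

Key step: step 6

Assumption: in steps 2 and 14 the catalyst antipode written is the one expected to give the required face (Re face of the transient aldehyde in step 2, Si face of the aldehyde in step 14). The face is what the route requires, and the mirror-image catalyst is taken if the sense of induction proves opposite. Step 8 is written for the catalyst enantiomer that gives closure on the C5' face anti to the C2' tether.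

**Step 1**
Reactants: 1 octane-1,8-diol
Product: 2 8-(benzyloxy)octan-1-ol
Conditions: NaH (1 equiv), BnBr (1 equiv), Bu4NI (cat.), diol in excess, THF, 0 °C → rt
Reagents that add atoms: benzyl bromide, BrCc1ccccc1
Why: Williamson etherification of the mono-alkoxide, in which an excess of the cheap symmetrical diol suppresses dibenzylation and the polar diol is washed out.

**Step 2**
Reactants: 2 8-(benzyloxy)octan-1-ol; 3 allyl acetate
Product: 4 (4S)-11-(benzyloxy)undec-1-en-4-ol
Conditions: [Ir(cod)Cl]2 (2.5 mol %), (R)-Cl,MeO-BIPHEP (5 mol %), 4-Cl-3-NO2-C6H3CO2H (10 mol %), Cs2CO3 (20 mol %), allyl acetate (excess), THF, 100 °C, sealed tube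
Reagents that add atoms: none
Why: Iridium-catalysed transfer-hydrogenative carbonyl allylation (Krische allylation), in which the cyclometallated π-allyliridium C,O-benzoate dehydrogenates 2 to the aldehyde and delivers allyl through a closed chair transition state to its Re face under control of the chiral bisphosphine, setting C2' as (S) while the benzyl ether is inert.

**Step 3**
Reactants: 5 (S)-γ-valerolactone
Product: 6 sodium (4S)-4-hydroxypentanoate
Conditions: NaOH (1.0 equiv), MeOH–H2O, rt; evaporate and dry
Reagents that add atoms: sodium hydroxide, [Na+].[OH-]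
Why: Saponification by acyl–oxygen cleavage leaves the C7'–O bond untouched, so the (S) centre is retained, and the carboxylate salt cannot relactonise.

**Step 4**
Reactants: 6 sodium (4S)-4-hydroxypentanoate
Product: 8 (4S)-4-[(tert-butyldimethylsilyl)oxy]pentanoic acid, via tert-butyldimethylsilyl (4S)-4-[(tert-butyldimethylsilyl)oxy]pentanoate 7 (not isolated)
Conditions: TBSCl (2.5 equiv), imidazole, DMF, rt; then K2CO3, MeOH–H2O, rt; aq. KHSO4 to pH 4, 0 °C
Reagents that add atoms: tert-butyldimethylsilyl chloride, CC(C)(C)[Si](C)(C)Cl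
Why: Bis-silylation followed by selective carbonate cleavage of the far more labile silyl ester is the standard access to a 4-silyloxy acid, and the silyl ether blocks relactonisation during the brief mild acidification.

**Step 5**
Reactants: 4 (4S)-11-(benzyloxy)undec-1-en-4-ol; 8 (4S)-4-[(tert-butyldimethylsilyl)oxy]pentanoic acid
Product: 9 (4S)-11-(benzyloxy)undec-1-en-4-yl (4S)-4-[(tert-butyldimethylsilyl)oxy]pentanoate
Conditions: EDC·HCl, DMAP, CH2Cl2, 0 °C → rt
Reagents that add atoms: none
Why: Steglich esterification makes O1'–C5' with retention at C2' because only the O–H bond of 4 is broken, and any minor enantiomer of 4 becomes a diastereomer from here on and can be removed downstream.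

**Step 6**
Reactants: 9 (4S)-11-(benzyloxy)undec-1-en-4-yl (4S)-4-[(tert-butyldimethylsilyl)oxy]pentanoate
Product: 11 (2S)-2-[7-(benzyloxy)heptyl]-5-{(3S)-3-[(tert-butyldimethylsilyl)oxy]butyl}-2,3-dihydrofuran, via the titanium alkylidene of 9 at C4' 10 (not isolated)
Conditions: TiCl4, TMEDA, Zn, PbCl2 (cat.), CH3CHBr2, THF–CH2Cl2, 0 → 65 °C; aq. K2CO3 work-up; basic Al2O3
Reagents that add atoms: none
Why: The reduced titanium ethylidene made from TiCl4, Zn and 1,1-dibromoethane exchanges with the only alkene of 9 (loss of propene) to give alkylidene 10, whose Ti=C4' adds across the only carbonyl, O=C5', to an oxatitanacyclobutane that cycloreverts to the C4'=C5' bond and a titanium oxo species; the other order (ester ethylidenation, then enol ether–olefin metathesis, again losing propene) ends in the same product. The closest known reaction type is the olefinic ester cyclization with Takai–Utimoto-type titanium alkylidenes, together with its two-stage form of ester methylenation and enol ether–olefin ring-closing metathesis, which is best documented for six- and seven-membered cyclic enol ethers and less often for five-membered ones. Ring A closes as a five-membered ring by ring-closing carbonyl–olefin metathesis through a bicyclo[3.2.0] oxatitanacycle, and the new double bond is endocyclic. No stereocentre is formed, and C2' and C7' are spectators because the TMEDA-buffered medium is neither acidic nor enolising. The step needs chemoselectivity and cyclic-over-acyclic partitioning: 9 holds one carbonyl and one unhindered terminal alkene, benzyl and TBS ethers are inert, and the ethylidene reagent olefinates esters more slowly than the methylidene so that alkene exchange can come first. Basic work-up and basic alumina keep the double bond at C4'=C5' and prevent hydrolysis.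

**Step 7**
Reactants: 11 (2S)-2-[7-(benzyloxy)heptyl]-5-{(3S)-3-[(tert-butyldimethylsilyl)oxy]butyl}-2,3-dihydrofuran
Product: 12 (2S)-4-{(5S)-5-[7-(benzyloxy)heptyl]-4,5-dihydrofuran-2-yl}butan-2-ol
Conditions: TBAF, THF, 0 °C → rt; aq. NaHCO3 work-up; Et3N-deactivated silica
Reagents that add atoms: none
Why: Fluoride desilylation is basic, so the acid-labile enol ether and the benzyl ether survive, and the basic work-up keeps 12 from cyclising without control.

**Step 8**
Reactants: 12 (2S)-4-{(5S)-5-[7-(benzyloxy)heptyl]-4,5-dihydrofuran-2-yl}butan-2-ol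
Product: 13 (2S,5R,7S)-2-[7-(benzyloxy)heptyl]-7-methyl-1,6-dioxaspiro[4.4]nonane
Conditions: confined imidodiphosphoric acid from 3,3'-bis(2,4,6-triethylphenyl)-BINOL (5 mol %, enantiomer chosen for the C5' configuration of 13), 4 Å MS, MTBE, −35 °C; Et3N quench; Et3N-deactivated silica
Reagents that add atoms: none
Why: Chiral Brønsted acid-catalysed kinetic spiroacetalization of a hydroxy enol ether, in which the confined bifunctional acid protonates C4' while its phosphoryl oxygen holds the C7' hydroxyl, so that O6' adds to C5' in a concerted asynchronous 5-exo-trig closure on the face anti to the C2' tether (catalyst antipode matched to this modest substrate bias), setting C5' as (R), the E,E isomer with each alkyl group trans to the oxygen of the other ring, and the product should not re-ionise at low temperature in an apolar medium.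

**Step 9**
Reactants: 13 (2S,5R,7S)-2-[7-(benzyloxy)heptyl]-7-methyl-1,6-dioxaspiro[4.4]nonane
Product: 14 7-[(2S,5R,7S)-7-methyl-1,6-dioxaspiro[4.4]nonan-2-yl]heptan-1-ol
Conditions: H2 (1 atm), 10 % Pd/C, solid NaHCO3, EtOAc, rt
Reagents that add atoms: none
Why: Catalytic hydrogenolysis of the benzyl ether, the only reducible group left, with solid bicarbonate neutralising acid traces of the catalyst so that C5' is not equilibrated.

**Step 10**
Reactants: 14 7-[(2S,5R,7S)-7-methyl-1,6-dioxaspiro[4.4]nonan-2-yl]heptan-1-ol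
Product: 15 7-[(2S,5R,7S)-7-methyl-1,6-dioxaspiro[4.4]nonan-2-yl]heptanal
Conditions: TPAP (5 mol %), NMO, 4 Å MS, CH2Cl2, rt; short Et3N-deactivated silica plug
Reagents that add atoms: none
Why: Ley–Griffith oxidation is neutral and stops at the aldehyde under anhydrous conditions, so the spiro centre is not exposed to acid.

**Step 11**
Reactants: 16 1-iodo-3,5-dimethoxybenzene
Product: 18 2-iodo-4,6-dimethoxybenzaldehyde, via (2-iodo-4,6-dimethoxybenzylidene)dimethyliminium chloride 17 (not isolated)
Conditions: POCl3, DMF, 0 → 90 °C; then ice–water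
Reagents that add atoms: N,N-dimethylformamide, CN(C)C=O; water, O
Why: Vilsmeier–Haack formylation goes to the position para to one methoxy group and ortho to the other (next to iodine) in preference to the position between the two methoxy groups, and the C–I carbon is meta to both donors and so is not prone to protodeiodination.

**Step 12**
Reactants: 18 2-iodo-4,6-dimethoxybenzaldehyde
Product: 19 2-iodo-4,6-dimethoxybenzoic acid
Conditions: NaClO2, NaH2PO4, 2-methyl-2-butene, t-BuOH–H2O, rt
Reagents that add atoms: sodium chlorite, [Na+].[O-]Cl=O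
Why: Pinnick oxidation, with 2-methyl-2-butene trapping hypochlorous acid so that the electron-rich ring is not chlorinated and the iodide is not oxidised.

**Step 13**
Reactants: 19 2-iodo-4,6-dimethoxybenzoic acid
Product: 20 methyl 2-iodo-4,6-dimethoxybenzoate
Conditions: MeI, K2CO3, DMF, rt
Reagents that add atoms: iodomethane, CI
Why: SN2 O-alkylation of the carboxylate avoids addition to the carbonyl of this di-ortho-substituted acid, for which Fischer esterification is slow.

**Step 14**
Reactants: 15 7-[(2S,5R,7S)-7-methyl-1,6-dioxaspiro[4.4]nonan-2-yl]heptanal; 20 methyl 2-iodo-4,6-dimethoxybenzoate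
Product: 23 (3R)-5,7-dimethoxy-3-{6-[(2S,5R,7S)-7-methyl-1,6-dioxaspiro[4.4]nonan-2-yl]hexyl}-2-benzofuran-1(3H)-one, via bis[3,5-dimethoxy-2-(methoxycarbonyl)phenyl]zinc 21 (not isolated), via methyl 2-{(1R)-1-hydroxy-7-[(2S,5R,7S)-7-methyl-1,6-dioxaspiro[4.4]nonan-2-yl]heptyl}-4,6-dimethoxybenzoate (formed as its zinc alkoxide) 22 (not isolated)
Conditions: 20 (2.4 equiv), Et2Zn (1.2 equiv), Li(acac) (cat.), NMP, rt; then (S)-3,3'-bis(morpholinomethyl)-H8-BINOL (10 mol %), THF; 15 (1 equiv), 0 °C → rt; pH 7 buffer; K2CO3 (cat.), MeOH, rt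
Reagents that add atoms: none
Why: Iodine–zinc exchange, favoured by the ortho ester and the two meta methoxy groups, gives the ester-tolerant diarylzinc 21, ligand-accelerated catalytic asymmetric aryl transfer from the chiral zinc aminonaphtholate to the Si face of the unbranched aldehyde sets C3 as (R), and the alkoxide of 22 closes the lactone by 5-exo-trig acyl substitution with loss of methoxide, all under non-acidic conditions that leave C5' alone.

**Compound list**
1 | octane-1,8-diol | OCCCCCCCCO | starting material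
2 | 8-(benzyloxy)octan-1-ol | OCCCCCCCCOCc1ccccc1 | intermediate
3 | allyl acetate | C=CCOC(C)=O | starting material
4 | (4S)-11-(benzyloxy)undec-1-en-4-ol | C=CC[C@H](CCCCCCCOCc1ccccc1)O | intermediate
5 | (S)-γ-valerolactone | C[C@H]1CCC(=O)O1 | starting material
6 | sodium (4S)-4-hydroxypentanoate | C[C@H](O)CCC(=O)[O-].[Na+] | intermediate
7 | tert-butyldimethylsilyl (4S)-4-[(tert-butyldimethylsilyl)oxy]pentanoate | CC(C)(C)[Si](C)(C)OC(=O)CC[C@H](C)O[Si](C)(C)C(C)(C)C | intermediate
8 | (4S)-4-[(tert-butyldimethylsilyl)oxy]pentanoic acid | OC(=O)CC[C@H](C)O[Si](C)(C)C(C)(C)C | intermediate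
9 | (4S)-11-(benzyloxy)undec-1-en-4-yl (4S)-4-[(tert-butyldimethylsilyl)oxy]pentanoate | C=CC[C@H](CCCCCCCOCc1ccccc1)OC(=O)CC[C@H](C)O[Si](C)(C)C(C)(C)C | intermediate
10 | titanium alkylidene of 9 at C4' (terminal CH2 replaced by TiCl2, TMEDA ligand omitted) | Cl[Ti](Cl)=CC[C@H](CCCCCCCOCc1ccccc1)OC(=O)CC[C@H](C)O[Si](C)(C)C(C)(C)C | intermediate
11 | (2S)-2-[7-(benzyloxy)heptyl]-5-{(3S)-3-[(tert-butyldimethylsilyl)oxy]butyl}-2,3-dihydrofuran | c1ccccc1COCCCCCCC[C@H]1CC=C(CC[C@H](C)O[Si](C)(C)C(C)(C)C)O1 | intermediate
12 | (2S)-4-{(5S)-5-[7-(benzyloxy)heptyl]-4,5-dihydrofuran-2-yl}butan-2-ol | c1ccccc1COCCCCCCC[C@H]1CC=C(CC[C@H](C)O)O1 | intermediate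
13 | (2S,5R,7S)-2-[7-(benzyloxy)heptyl]-7-methyl-1,6-dioxaspiro[4.4]nonane | c1ccccc1COCCCCCCC[C@H]1CC[C@@]2(CC[C@H](C)O2)O1 | intermediate
14 | 7-[(2S,5R,7S)-7-methyl-1,6-dioxaspiro[4.4]nonan-2-yl]heptan-1-ol | OCCCCCCC[C@H]1CC[C@@]2(CC[C@H](C)O2)O1 | intermediate
15 | 7-[(2S,5R,7S)-7-methyl-1,6-dioxaspiro[4.4]nonan-2-yl]heptanal | O=CCCCCCC[C@H]1CC[C@@]2(CC[C@H](C)O2)O1 | intermediate
16 | 1-iodo-3,5-dimethoxybenzene | COc1cc(I)cc(OC)c1 | starting material
17 | (2-iodo-4,6-dimethoxybenzylidene)dimethyliminium chloride | COc1cc(I)c(C=[N+](C)C)c(OC)c1.[Cl-] | intermediate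
18 | 2-iodo-4,6-dimethoxybenzaldehyde | COc1cc(I)c(C=O)c(OC)c1 | intermediate
19 | 2-iodo-4,6-dimethoxybenzoic acid | COc1cc(I)c(C(=O)O)c(OC)c1 | intermediate
20 | methyl 2-iodo-4,6-dimethoxybenzoate | COC(=O)c1c(I)cc(OC)cc1OC | intermediate
21 | bis[3,5-dimethoxy-2-(methoxycarbonyl)phenyl]zinc | COC(=O)c1c(OC)cc(OC)cc1[Zn]c1cc(OC)cc(OC)c1C(=O)OC | intermediate
22 | methyl 2-{(1R)-1-hydroxy-7-[(2S,5R,7S)-7-methyl-1,6-dioxaspiro[4.4]nonan-2-yl]heptyl}-4,6-dimethoxybenzoate (drawn as the free alcohol) | COC(=O)c1c(OC)cc(OC)cc1[C@@H](CCCCCC[C@H]3CC[C@@]4(CC[C@H](C)O4)O3)O | intermediate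
23 | (3R)-5,7-dimethoxy-3-{6-[(2S,5R,7S)-7-methyl-1,6-dioxaspiro[4.4]nonan-2-yl]hexyl}-2-benzofuran-1(3H)-one | COc1cc(OC)c2c(c1)[C@@H](CCCCCC[C@H]1CC[C@@]3(CC[C@H](C)O3)O1)OC2=O | target

Total step count: 14.
Longest linear sequence: 9 steps (1, 2, 5, 6, 7, 8, 9, 10, 14).

**Steps most likely to fail**

Step 6. The alkylidene may olefinate the ester before it exchanges with the alkene, so that the material stops short of ring closure. Five-membered closure is also the less documented case, and the dihydrofuran may hydrolyse or isomerise on work-up.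
- The fallback sets out from 9.
- Petasis methylenation (Cp2TiMe2, toluene, 70 °C) gives the isolable acyclic enol ether tert-butyl{[(2S)-5-{[(4S)-11-(benzyloxy)undec-1-en-4-yl]oxy}hex-5-en-2-yl]oxy}dimethylsilane F1.
- A separate catalytic enol ether–olefin ring-closing metathesis with a molybdenum imido alkylidene (benzene, rt to 60 °C, loss of ethene) closes the ring.
- The fallback comes back to the route at 11.

Step 8. Facial selectivity at C5' may be poor. The substrate bias is weak, cyclisation by adventitious acid competes with the chiral catalyst, and the spiro centre may epimerise afterwards.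
- The fallback sets out from 12, or from any epimer mixture obtained, and replaces kinetic control by equilibration with recycling.
- PPTS (cat.), CH2Cl2, rt gives the shallow thermodynamic mixture of 13 and its spiro epimer (2S,5S,7S)-2-[7-(benzyloxy)heptyl]-7-methyl-1,6-dioxaspiro[4.4]nonane F2.
- The two are separated by preparative HPLC and F2 is returned to the equilibration.
- The material funnels into 13, where the route resumes.

Step 14. Aryl transfer from the ester-chelated arylzinc may be sluggish, enantiofacial discrimination on an unbranched aldehyde may be low, and ethyl transfer or enolisation may compete.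
- The fallback sets out from 15.
- 3,5-Dimethoxyphenylmagnesium bromide (from commercial 1-bromo-3,5-dimethoxybenzene) adds to give 1-(3,5-dimethoxyphenyl)-7-[(2S,5R,7S)-7-methyl-1,6-dioxaspiro[4.4]nonan-2-yl]heptan-1-ol F3 as C1 epimers.
- Ley–Griffith oxidation gives 1-(3,5-dimethoxyphenyl)-7-[(2S,5R,7S)-7-methyl-1,6-dioxaspiro[4.4]nonan-2-yl]heptan-1-one F4.
- Noyori-type asymmetric transfer hydrogenation (RuCl(p-cymene)[(R,R)-TsDPEN], HCO2Na, aqueous MeOH, non-acidic) gives (1R)-1-(3,5-dimethoxyphenyl)-7-[(2S,5R,7S)-7-methyl-1,6-dioxaspiro[4.4]nonan-2-yl]heptan-1-ol F5.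
- NBS (NaHCO3-buffered MeCN, 0 °C) brominates ortho to the side chain and para to a methoxy group to give (1R)-1-(2-bromo-3,5-dimethoxyphenyl)-7-[(2S,5R,7S)-7-methyl-1,6-dioxaspiro[4.4]nonan-2-yl]heptan-1-ol F6.
- Palladium-catalysed carbonylative lactonization (Pd(OAc)2, dppp, CO 1 atm, Et3N, toluene, 90 °C) closes the phthalide.
- The fallback comes back to the route at 23.

**Further compounds**
F1 | step 6 | tert-butyl{[(2S)-5-{[(4S)-11-(benzyloxy)undec-1-en-4-yl]oxy}hex-5-en-2-yl]oxy}dimethylsilane | C=CC[C@H](CCCCCCCOCc1ccccc1)OC(=C)CC[C@H](C)O[Si](C)(C)C(C)(C)C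
F2 | step 8 | (2S,5S,7S)-2-[7-(benzyloxy)heptyl]-7-methyl-1,6-dioxaspiro[4.4]nonane | c1ccccc1COCCCCCCC[C@H]1CC[C@]2(CC[C@H](C)O2)O1
F3 | step 14 | 1-(3,5-dimethoxyphenyl)-7-[(2S,5R,7S)-7-methyl-1,6-dioxaspiro[4.4]nonan-2-yl]heptan-1-ol (C1 epimers) | COc1cc(OC)cc(c1)C(O)CCCCCC[C@H]1CC[C@@]2(CC[C@H](C)O2)O1
F4 | step 14 | 1-(3,5-dimethoxyphenyl)-7-[(2S,5R,7S)-7-methyl-1,6-dioxaspiro[4.4]nonan-2-yl]heptan-1-one | COc1cc(OC)cc(c1)C(=O)CCCCCC[C@H]1CC[C@@]2(CC[C@H](C)O2)O1
F5 | step 14 | (1R)-1-(3,5-dimethoxyphenyl)-7-[(2S,5R,7S)-7-methyl-1,6-dioxaspiro[4.4]nonan-2-yl]heptan-1-ol | COc1cc(OC)cc(c1)[C@@H](CCCCCC[C@H]1CC[C@@]2(CC[C@H](C)O2)O1)O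
F6 | step 14 | (1R)-1-(2-bromo-3,5-dimethoxyphenyl)-7-[(2S,5R,7S)-7-methyl-1,6-dioxaspiro[4.4]nonan-2-yl]heptan-1-ol | COc1cc(OC)c(Br)c(c1)[C@@H](CCCCCC[C@H]1CC[C@@]2(CC[C@H](C)O2)O1)O
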